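A direct plan would keep both benzene rings as bought arenes and join them at the aryl C3–O bond of ring B. 2,4-Dimethoxy-6-pentylbenzoic acid (A1) would be dehydrated with hydrogen peroxide to its diaroyl peroxide (A2), 5-propylresorcinol (A3) would be carboxylated to 2,4-dihydroxy-6-propylbenzoic acid (A4), and the phenolate of A4 would be aroyloxylated at C3 by A2. Its weakest steps would be:
- the peroxide formation: a hindered acid, an electron-rich peroxide that could not be stored, and half of A1 spent as leaving group;
- the C–H aroyloxylation: no precedent on a free resorcylic acid, and the phenolate could as well attack at C5, be O-acylated or start radical decay of A2 by electron transfer;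
- the carboxylation of A3: reversible, and A4 would have to pass a basic step unprotected although it decarboxylates easily.

The route rests on a ring disconnection, not on an ester or aryl–oxygen disconnection. Ring B is cut at C1–C2 and C5–C6 into benzyl hex-2-ynoate and a dimedone-derived 1,3-bis(silyloxy)cyclohexadiene whose central carbon already carries the hindered aroyloxy group: the O–C2–C3(OCOAr)–C4–O array of ring B is read as a masked 2-acyloxy-1,3-diketone. One Diels–Alder/retro-Diels–Alder operation (loss of isobutene) then builds ring B with all six substituents in place and the carboxyl group protected. No peroxide is made, no phenol is oxygenated or acylated, so no choice among three phenolic oxygens arises, and no resorcinol is carboxylated.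

Key step: step 7

Remark: the target has no stereocentre; enolised 1,3-diones are drawn as one tautomer.

Step 1
Reactants: 1 1,3-dimethoxy-5-pentylbenzene
Product: 3 2,4-dimethoxy-6-pentylbenzaldehyde, via aryl iminium chloride 2 (not isolated)
Conditions: POCl3 (1.3 equiv), DMF, 0 °C to 70 °C, 3 h; then ice-water, 50 °C, 1 h
Reagents that add atoms: N,N-dimethylformamide, CN(C)C=O; water, O
Why: Vilsmeier–Haack formylation, in which the chloroiminium ion should attack the ring carbon para to one methoxy group and ortho to the other rather than the more crowded carbon between the two methoxy groups, and water hydrolyses iminium salt 2 to the aldehyde.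

Step 2
Reactants: 3 2,4-dimethoxy-6-pentylbenzaldehyde
Product: 4 2,4-dimethoxy-6-pentylbenzoic acid
Conditions: NaClO2 (1.5 equiv), NaH2PO4 (1.5 equiv), 2-methylbut-2-ene (10 equiv), tBuOH/H2O, rt
Reagents that add atoms: sodium chlorite, [Na+].[O-]Cl=O
Why: Pinnick chlorite oxidation should convert the hindered, electron-rich aldehyde into the acid without ring chlorination, because 2-methylbut-2-ene removes the hypochlorous acid as it forms.

Step 3
Reactants: 5 5,5-dimethylcyclohexane-1,3-dione (dimedone)
Product: 6 2-diazo-5,5-dimethylcyclohexane-1,3-dione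
Conditions: 4-acetamidobenzenesulfonyl azide (1.05 equiv), Et3N (1.2 equiv), MeCN, 0 °C to rt
Reagents that add atoms: 4-acetamidobenzenesulfonyl azide, CC(=O)Nc1ccc(cc1)S(=O)(=O)N=[N+]=[N-]
Why: Regitz diazo transfer to the doubly activated methylene group of a cyclic 1,3-dione, driven by loss of the sulfonamide.

Step 4
Reactants: 4 2,4-dimethoxy-6-pentylbenzoic acid; 6 2-diazo-5,5-dimethylcyclohexane-1,3-dione
Product: 7 2-hydroxy-4,4-dimethyl-6-oxocyclohex-1-en-1-yl 2,4-dimethoxy-6-pentylbenzoate (enol form of the 2-aroyloxy-1,3-dione)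
Conditions: 6 (1.1 equiv, added over 2 h), Rh2(OAc)4 (1 mol%), PhF, 70 °C, N2
Reagents that add atoms: none
Why: Rhodium-carbenoid O–H insertion into a carboxylic acid, in which the electrophilic carbenoid formed from 6 by loss of nitrogen should be captured by the carboxyl oxygen of 4 faster than by its ester-deactivated ring, and the product rests as the enolised vinylogous acid in which the di-ortho-substituted aroyl group is too hindered to move to the neighbouring enol oxygen.

Step 5
Reactants: 8 hex-2-ynoic acid
Product: 9 benzyl hex-2-ynoate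
Conditions: BnBr (1.1 equiv), KHCO3 (1.2 equiv), DMF, rt
Reagents that add atoms: benzyl bromide, BrCc1ccccc1
Why: Carboxylate O-alkylation (SN2 on benzyl bromide) with a weak base that should esterify the acid without isomerising the conjugated alkyne to the allene.

Step 6
Reactants: 7 2-hydroxy-4,4-dimethyl-6-oxocyclohex-1-en-1-yl 2,4-dimethoxy-6-pentylbenzoate
Product: 11 4,4-dimethyl-2,6-bis(trimethylsilyloxy)cyclohexa-1,5-dien-1-yl 2,4-dimethoxy-6-pentylbenzoate, via monosilyl enol ether 10 (not isolated)
Conditions: TMSOTf (2.4 equiv), Et3N (3 equiv), Et2O, 0 °C to rt, Ar; dilute with pentane, filter, evaporate, use crude at once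
Reagents that add atoms: trimethylsilyl trifluoromethanesulfonate, C[Si](C)(C)OS(=O)(=O)C(F)(F)F
Why: Soft enolisation with a silyl triflate and a tertiary amine, in which O-silylation of the enol gives 10, a second silylation on the carbonyl oxygen makes a 1,3-dioxyallyl cation, and loss of a proton from either of the two equivalent alpha-CH2 groups gives the same cross-conjugated diene, so that no strong base ever meets the aryl ester.

Step 7
Reactants: 11 4,4-dimethyl-2,6-bis(trimethylsilyloxy)cyclohexa-1,5-dien-1-yl 2,4-dimethoxy-6-pentylbenzoate; 9 benzyl hex-2-ynoate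
Product: 14 benzyl 3-[(2,4-dimethoxy-6-pentylbenzoyl)oxy]-2,4-dihydroxy-6-propylbenzoate, via bicyclooctadiene adduct 12 (not isolated), via bis-silyl arene 13 (not isolated)
Conditions: 11 (2 equiv), 9 (1 equiv), neat, sealed tube, 140 °C, 24–36 h, Ar; then THF/MeOH, 1 M HCl, 0 °C, 30 min (7 is recovered from the excess diene)
Reagents that add atoms: none
Why: Alder–Rickert benzannulation, that is a thermal Diels–Alder reaction of a 1,3-bis(silyloxy)cyclohexa-1,3-diene with an alkynoate followed by retro-Diels–Alder loss of an alkene, the closest known case being the reaction of the parent dimedone-derived bis(silyloxy)diene with beta-alkyl alkynoates to give 6-alkyl-2,4-dihydroxybenzoates. Ring B is closed by an intermolecular [4+2] cycloaddition that forms C1–C2 and C5–C6 (ring B numbering of the target) and gives bicyclo[2.2.2]octadiene 12, and it becomes aromatic by a retro-[4+2] in which the CH2–CMe2 bridge leaves as isobutene; the gem-dimethyl group keeps the diene from aromatising on its own before it reacts. The step needs one regiochemistry, and both silyloxy groups should enforce it: they raise the HOMO coefficient at the unsubstituted CH terminus of the diene, which bonds to the propyl-bearing beta-carbon of the ynoate (largest LUMO coefficient), so that the ester carbon ends up next to a silyloxy carbon and the propyl group next to the ring CH, a bias that the weakly donating aroyloxy group on the central carbon cannot override. The [1,5]-hydrogen shift open to 11 is degenerate, so prolonged heating should not produce an isomeric diene. The two bridgehead stereocentres of racemic 12 are erased on aromatisation, so no stereochemistry has to be controlled, and cold dilute acid then cleaves the two aryl silyl ethers of 13 while the benzyl ester and the hindered depside ester, never exposed to base, stay in place.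

Step 8
Reactants: 14 benzyl 3-[(2,4-dimethoxy-6-pentylbenzoyl)oxy]-2,4-dihydroxy-6-propylbenzoate
Product: 15 3-[(2,4-dimethoxy-6-pentylbenzoyl)oxy]-2,4-dihydroxy-6-propylbenzoic acid (target)
Conditions: H2 (1 atm), 10% Pd/C, EtOAc, rt; filter, evaporate below 30 °C
Reagents that add atoms: none
Why: Hydrogenolysis of a benzyl ester over palladium on carbon, neutral conditions at room temperature under which the aryl ester should not migrate and the beta-resorcylic acid should not decarboxylate.

Compound list
1 | 1,3-dimethoxy-5-pentylbenzene | CCCCCc1cc(OC)cc(OC)c1 | starting material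
2 | N-[(2,4-dimethoxy-6-pentylphenyl)methylidene]-N-methylmethanaminium chloride | CCCCCc1cc(OC)cc(OC)c1C=[N+](C)C.[Cl-] | intermediate (not isolated)
3 | 2,4-dimethoxy-6-pentylbenzaldehyde | CCCCCc1cc(OC)cc(OC)c1C=O | intermediate
4 | 2,4-dimethoxy-6-pentylbenzoic acid | CCCCCc1cc(OC)cc(OC)c1C(=O)O | intermediate
5 | 5,5-dimethylcyclohexane-1,3-dione | CC1(C)CC(=O)CC(=O)C1 | starting material
6 | 2-diazo-5,5-dimethylcyclohexane-1,3-dione | CC1(C)CC(=O)C(=[N+]=[N-])C(=O)C1 | intermediate
7 | 2-hydroxy-4,4-dimethyl-6-oxocyclohex-1-en-1-yl 2,4-dimethoxy-6-pentylbenzoate | CCCCCc1cc(OC)cc(OC)c1C(=O)OC1=C(O)CC(C)(C)CC1=O | intermediate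
8 | hex-2-ynoic acid | CCCC#CC(=O)O | starting material
9 | benzyl hex-2-ynoate | CCCC#CC(=O)OCc1ccccc1 | intermediate
10 | 4,4-dimethyl-6-oxo-2-(trimethylsilyloxy)cyclohex-1-en-1-yl 2,4-dimethoxy-6-pentylbenzoate | CCCCCc1cc(OC)cc(OC)c1C(=O)OC1=C(O[Si](C)(C)C)CC(C)(C)CC1=O | intermediate (not isolated)
11 | 4,4-dimethyl-2,6-bis(trimethylsilyloxy)cyclohexa-1,5-dien-1-yl 2,4-dimethoxy-6-pentylbenzoate | CCCCCc1cc(OC)cc(OC)c1C(=O)OC1=C(O[Si](C)(C)C)CC(C)(C)C=C1O[Si](C)(C)C | intermediate
12 | benzyl 6-[(2,4-dimethoxy-6-pentylbenzoyl)oxy]-8,8-dimethyl-3-propyl-1,5-bis(trimethylsilyloxy)bicyclo[2.2.2]octa-2,5-diene-2-carboxylate (racemic, both stereocentres erased in the same step) | CCCCCc1cc(OC)cc(OC)c1C(=O)OC1=C(O[Si](C)(C)C)C2C(CCC)=C(C(=O)OCc3ccccc3)C1(O[Si](C)(C)C)CC2(C)C | intermediate (not isolated)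
13 | benzyl 3-[(2,4-dimethoxy-6-pentylbenzoyl)oxy]-6-propyl-2,4-bis(trimethylsilyloxy)benzoate | CCCCCc1cc(OC)cc(OC)c1C(=O)Oc1c(O[Si](C)(C)C)cc(CCC)c(C(=O)OCc2ccccc2)c1O[Si](C)(C)C | intermediate (not isolated)
14 | benzyl 3-[(2,4-dimethoxy-6-pentylbenzoyl)oxy]-2,4-dihydroxy-6-propylbenzoate | CCCCCc1cc(OC)cc(OC)c1C(=O)Oc1c(O)cc(CCC)c(C(=O)OCc2ccccc2)c1O | intermediate
15 | 3-[(2,4-dimethoxy-6-pentylbenzoyl)oxy]-2,4-dihydroxy-6-propylbenzoic acid (achiral) | CCCCCc1cc(OC)cc(OC)c1C(=O)Oc1c(O)cc(CCC)c(C(=O)O)c1O | target

Total step count: 8. Longest linear sequence: 6 steps (steps 1, 2, 4, 6, 7, 8, from 1,3-dimethoxy-5-pentylbenzene).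

Steps most likely to fail

Step 7. The cycloaddition may be slower than the thermal decay of diene 11, since the ynoate is trisubstituted and activated by one ester only, or the central aroyloxy group may erode the regiocontrol. The fallback sets out from acid 4 and comes back to the route at 14; it makes ring B as a cyclohexane-1,3-dione and oxidises it. Dibenzyl malonate and (E)-hept-3-en-2-one would be joined by Michael addition and Claisen ring closure (KOtBu, THF) to benzyl 2,4-dioxo-6-propylcyclohexane-1-carboxylate F1. Diazo transfer to the methylene group between the two ketones would give benzyl 3-diazo-2,4-dioxo-6-propylcyclohexane-1-carboxylate F2. Rh2(OAc)4 with acid 4 would give benzyl 3-[(2,4-dimethoxy-6-pentylbenzoyl)oxy]-2,4-dioxo-6-propylcyclohexane-1-carboxylate F3, and dehydrogenation (DDQ, dioxane) would aromatise it to 14.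

Step 4. The carbenoid may attack the electron-rich ring of 4, rearrange by Wolff ring contraction, or insert a second time into the enol O–H of the product. The fallback sets out from dimedone 5 and comes back at 7 by a polar path without a metal carbene. Dimedone would be turned with PhI(OAc)2 and KOH in methanol into its bench-stable iodonium ylide, 5,5-dimethyl-2-(phenyl-λ3-iodanylidene)cyclohexane-1,3-dione F4. Warming F4 with acid 4 in MeCN should protonate the ylide carbon and let the carboxylate displace iodobenzene to give 7.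

Step 6. The second enolisation may stall at 10, the aroyl group may move to a neighbouring enol oxygen, or the diene may hydrolyse on isolation. The fallback sets out from 7 and comes back at the target 15, replacing one silyl ether by a benzyl ether that the last step removes anyway.
- Compound 7 would be condensed with benzyl alcohol (TsOH, benzene, Dean–Stark) to the chromatographable vinylogous ester 2-(benzyloxy)-4,4-dimethyl-6-oxocyclohex-1-en-1-yl 2,4-dimethoxy-6-pentylbenzoate F5.
- Kinetic enolisation (LDA, THF, −78 °C, TMSCl present) would give 2-(benzyloxy)-4,4-dimethyl-6-(trimethylsilyloxy)cyclohexa-1,5-dien-1-yl 2,4-dimethoxy-6-pentylbenzoate F6.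
- F6 and 9 under the conditions of step 7 would pass through the bicyclic adduct F7 and the aryl silyl ether F8 to benzyl 2-(benzyloxy)-3-[(2,4-dimethoxy-6-pentylbenzoyl)oxy]-4-hydroxy-6-propylbenzoate F9.
- The hydrogenolysis of step 8 would remove both benzyl groups of F9 to give 15.

Further compounds
F1 | step 7 | benzyl 2,4-dioxo-6-propylcyclohexane-1-carboxylate (racemic, enolised; stereocentres erased on aromatisation) | CCCC1CC(=O)CC(=O)C1C(=O)OCc1ccccc1
F2 | step 7 | benzyl 3-diazo-2,4-dioxo-6-propylcyclohexane-1-carboxylate (racemic) | CCCC1CC(=O)C(=[N+]=[N-])C(=O)C1C(=O)OCc1ccccc1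
F3 | step 7 | benzyl 3-[(2,4-dimethoxy-6-pentylbenzoyl)oxy]-2,4-dioxo-6-propylcyclohexane-1-carboxylate (racemic, enolised) | CCCCCc1cc(OC)cc(OC)c1C(=O)OC1C(=O)CC(CCC)C(C(=O)OCc2ccccc2)C1=O
F4 | step 4 | 5,5-dimethyl-2-(phenyl-λ3-iodanylidene)cyclohexane-1,3-dione | CC1(C)CC(=O)[C-]([I+]c2ccccc2)C(=O)C1
F5 | step 6 | 2-(benzyloxy)-4,4-dimethyl-6-oxocyclohex-1-en-1-yl 2,4-dimethoxy-6-pentylbenzoate | CCCCCc1cc(OC)cc(OC)c1C(=O)OC1=C(OCc2ccccc2)CC(C)(C)CC1=O
F6 | step 6 | 2-(benzyloxy)-4,4-dimethyl-6-(trimethylsilyloxy)cyclohexa-1,5-dien-1-yl 2,4-dimethoxy-6-pentylbenzoate | CCCCCc1cc(OC)cc(OC)c1C(=O)OC1=C(OCc2ccccc2)CC(C)(C)C=C1O[Si](C)(C)C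
F7 | step 6 | benzyl 1-(benzyloxy)-6-[(2,4-dimethoxy-6-pentylbenzoyl)oxy]-8,8-dimethyl-3-propyl-5-(trimethylsilyloxy)bicyclo[2.2.2]octa-2,5-diene-2-carboxylate (racemic) | CCCCCc1cc(OC)cc(OC)c1C(=O)OC1=C(O[Si](C)(C)C)C2C(CCC)=C(C(=O)OCc3ccccc3)C1(OCc4ccccc4)CC2(C)C
F8 | step 6 | benzyl 2-(benzyloxy)-3-[(2,4-dimethoxy-6-pentylbenzoyl)oxy]-6-propyl-4-(trimethylsilyloxy)benzoate | CCCCCc1cc(OC)cc(OC)c1C(=O)Oc1c(O[Si](C)(C)C)cc(CCC)c(C(=O)OCc2ccccc2)c1OCc1ccccc1
F9 | step 6 | benzyl 2-(benzyloxy)-3-[(2,4-dimethoxy-6-pentylbenzoyl)oxy]-4-hydroxy-6-propylbenzoate | CCCCCc1cc(OC)cc(OC)c1C(=O)Oc1c(O)cc(CCC)c(C(=O)OCc2ccccc2)c1OCc1ccccc1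
A1 | direct plan | 2,4-dimethoxy-6-pentylbenzoic acid | CCCCCc1cc(OC)cc(OC)c1C(=O)O
A2 | direct plan | bis(2,4-dimethoxy-6-pentylbenzoyl) peroxide | CCCCCc1cc(OC)cc(OC)c1C(=O)OOC(=O)c1c(CCCCC)cc(OC)cc1OC
A3 | direct plan | 5-propylbenzene-1,3-diol | CCCc1cc(O)cc(O)c1
A4 | direct plan | 2,4-dihydroxy-6-propylbenzoic acid | CCCc1cc(O)cc(O)c1C(=O)O
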